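**Plan**

1. Retrosynthesis: the two acetates and the C8=C17 methylene (Wittig on a C8 ketone) are removed first. Ring A is then cut at C1–C10 and C2–C3, releasing methyl acrylate (C1–C2 plus a temporary ester) from a seco-ring-A aldehyde. That aldehyde is cut at C4–C5 (nitrile carbanion), C10=C20 (Mannich methylenation) and C9–C11 (conjugate addition).
2. Enabling feature: in ring A the oxygenated C3 and the methyl-bearing quaternary C10 are 1,4-related through the gem-dimethyl C4 and C5. With C10 held as an exocyclic methylene on ring B, the precursor is an α,α-dimethyl γ,δ-unsaturated aldehyde: hydrogen-atom transfer turns C10=CH2 into the C10 radical plus the C20 methyl, and one acrylate bridges C10 and C3.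
3. Forward order: side-chain iodide from (S)-linalool by one-carbon degradation; ring B from a commercial cyclohexenone ketal; ring A closed last by the annulation; then C3 oxidation, de-esterification and reduction, unmasking and methylenation of C8, diacetylation.
4. Stereochemistry: C13 from (S)-linalool; C9 by ligand-controlled copper conjugate addition; C5 relayed from C9 in an allylpalladium hydrogenolysis; C10 by anti addition to the ring B radical; C3 by equatorial hydride attack (axial 3α-alcohol); C9 remains the thermodynamic epimer next to the late C8 ketone.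

Key step: step 9

Remark: (S)-(+)-linalool of high enantiomeric purity is taken as commercially available; carbon numbers are those of the labdane skeleton.

**Route**

Step 1
Reactants: 1 (S)-(+)-linalool
Product: 2 (S)-linalool triethylsilyl ether
Conditions: Et3SiOTf, 2,6-lutidine, CH2Cl2, −78 → 0 °C
Reagents that add atoms: triethylsilyl trifluoromethanesulfonate, CC[Si](CC)(CC)OS(=O)(=O)C(F)(F)F
Why: Silylation of a tertiary alcohol with a silyl triflate and a hindered pyridine base is standard, leaves the stereocentre untouched and masks the tertiary allylic hydroxyl through the organometallic and palladium steps.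

Step 2
Reactants: 2 (S)-linalool triethylsilyl ether
Product: 4 (S)-4-methyl-4-(triethylsilyloxy)hex-5-enal, via ozonide 3 (not isolated)
Conditions: O3, CH2Cl2, −78 °C (Sudan Red 7B end point); then PPh3, −78 → 20 °C
Reagents that add atoms: ozone, [O-][O+]=O
Why: Ozonolysis with reductive work-up should cleave the electron-rich trisubstituted alkene well before the hindered monosubstituted vinyl group next to the silyloxy-bearing quaternary carbon, the indicator dye marking the end point.

Step 3
Reactants: 4 (S)-4-methyl-4-(triethylsilyloxy)hex-5-enal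
Product: 5 (S)-4-methyl-4-(triethylsilyloxy)hex-5-enoic acid
Conditions: NaClO2, NaH2PO4, 2-methylbut-2-ene, t-BuOH/H2O, 0 → 20 °C
Reagents that add atoms: sodium chlorite, [Na+].[O-]Cl=O
Why: Pinnick oxidation converts the aldehyde into the acid under buffered conditions that spare the alkene and the silyl ether.

Step 4
Reactants: 5 (S)-4-methyl-4-(triethylsilyloxy)hex-5-enoic acid
Product: 7 (S)-5-iodo-3-methyl-3-(triethylsilyloxy)pent-1-ene, via Barton ester 6 (not isolated)
Conditions: 1-hydroxypyridine-2(1H)-thione, DCC, DMAP (cat.), CH2Cl2, 0 → 20 °C, dark; then CHI3, hν (tungsten lamp), 20 °C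
Reagents that add atoms: iodoform, IC(I)I
Why: Barton decarboxylation with iodoform as iodine-atom donor removes one carbon through a primary radical that has only 4-exo or 5-endo paths to the vinyl group and should therefore be trapped cleanly as the iodide.

Step 5
Reactants: 7 (S)-5-iodo-3-methyl-3-(triethylsilyloxy)pent-1-ene; 8 1,4-dioxaspiro[4.5]dec-6-en-8-one
Product: 13 (6R)-7-methylidene-6-[(3S)-3-methyl-3-(triethylsilyloxy)pent-4-en-1-yl]-1,4-dioxaspiro[4.5]decan-8-one, via Grignard reagent 9 (not isolated), via magnesium enolate 10 (not isolated), via Mannich base 11 (not isolated), via ammonium iodide 12 (not isolated)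
Conditions: Mg, Et2O, 20 °C; then 8, CuBr·SMe2 (cat.), (R)-1-[(SP)-2-(diphenylphosphino)ferrocenyl]ethyldicyclohexylphosphine (cat.), t-BuOMe, −75 °C; then CH2=NMe2+ I−, THF, −75 → 20 °C; then MeI; then aq NaHCO3
Reagents that add atoms: N,N-dimethylmethyleneiminium iodide (Eschenmoser's salt), C=[N+](C)C.[I-]
Why: Copper-catalysed enantioselective conjugate addition of the Grignard reagent sets C9 under control of the chiral ferrocenyl diphosphine (the ligand enantiomer being the one that gives the C9 configuration drawn), and the regiodefined magnesium enolate is captured at C10 by the iminium salt (Mannich reaction) and turned into the exocyclic enone by quaternisation and Hofmann-type elimination.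

Step 6
Reactants: 13 the exocyclic enone; 14 isobutyronitrile
Product: 17 (6R,8R)-8-(2-cyanopropan-2-yl)-7-methylidene-6-[(3S)-3-methyl-3-(triethylsilyloxy)pent-4-en-1-yl]-1,4-dioxaspiro[4.5]decan-8-yl methyl carbonate, via lithiated nitrile 15 (not isolated), via lithium alkoxide 16 (not isolated)
Conditions: LiN(i-Pr)2, THF, −78 °C; CeCl3; then 13, −78 °C; then ClCO2Me, −78 → 0 °C
Reagents that add atoms: methyl chloroformate, COC(=O)Cl
Why: 1,2-Addition of the cerium-modified nitrile-stabilised tertiary carbanion to the ketone (nitrile aldol-type addition, the cerium additive suppressing enolisation and conjugate addition) from the face opposite the quasi-axial C9 side chain forms the C4–C5 bond, and the alkoxide is acylated in the flask to the tertiary allylic carbonate.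

Step 7
Reactants: 17 the tertiary allylic carbonate
Product: 18 2-methyl-2-[(6R,8R)-7-methylidene-6-[(3S)-3-methyl-3-(triethylsilyloxy)pent-4-en-1-yl]-1,4-dioxaspiro[4.5]decan-8-yl]propanenitrile
Conditions: Pd(OAc)2 (cat.), n-Bu3P (cat.), HCO2H, Et3N, THF, 45 °C
Reagents that add atoms: none
Why: Palladium-catalysed hydrogenolysis of the allylic carbonate with formate (Tsuji–Trost-type allylic reduction) delivers hydride from zerovalent-palladium-derived allylpalladium to the more substituted allyl terminus and so keeps the exocyclic alkene, the metal sitting on the ring face opposite the C9 side chain (ionisation with inversion, or π–σ–π equilibration through the CH2 terminus) so that the new C5–H is anti and the CMe2CN group syn to the side chain.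

Step 8
Reactants: 18 the nitrile
Product: 20 2-methyl-2-[(6R,8R)-7-methylidene-6-[(3S)-3-methyl-3-(triethylsilyloxy)pent-4-en-1-yl]-1,4-dioxaspiro[4.5]decan-8-yl]propanal, via aluminium aldimine 19 (not isolated)
Conditions: i-Bu2AlH, toluene, −78 → 0 °C; then aq tartaric acid, 0 °C
Reagents that add atoms: water, O
Why: Partial reduction of the tertiary nitrile with i-Bu2AlH stops at the N-aluminio aldimine, which mild aqueous acid hydrolyses to the neopentyl aldehyde without touching the ketal, the silyl ether or any stereocentre.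

Step 9
Reactants: 20 the γ,δ-unsaturated aldehyde; 21 methyl acrylate
Product: 22 methyl (13S)-8,8-(ethylenedioxy)-3-hydroxy-13-(triethylsilyloxy)-17-norlabd-14-ene-2-carboxylate (mixture at C2 and C3)
Conditions: Fe(acac)3 (cat.), PhSiH3, EtOH/ethylene glycol, 60 °C
Reagents that add atoms: none
Why: An iron hydride formed from Fe(acac)3 and PhSiH3 transfers a hydrogen atom to the CH2 terminus of the exocyclic C10=C20 alkene (Mukaiyama-type hydrogen-atom transfer), the tertiary C10 radical adds to the β-carbon of 21 (Giese addition, C1–C10 bond), and the α-ester radical is reduced by divalent iron to an iron enolate that adds to the C3 aldehyde (aldol addition, C2–C3 bond). The closest known reaction type is the iron-hydride-initiated radical–polar crossover annulation of γ,δ-unsaturated aldehydes with α,β-unsaturated carbonyl acceptors, an extension of the reductive olefin–acceptor coupling. Ring A closes by a 6-(enolexo)-exo-trig aldol addition that follows the intermolecular radical addition, so the event is a formal [4+2] union of the C10–C5–C4–C3 unit with the two-carbon acceptor. The quaternary C10 centre is controlled by ring B: the acrylate approaches the radical anti to the two flanking β-substituents (CMe2CHO on C5 and the side chain on C9), which places C1 trans to C4 and C11 and C20 on the β-face (trans-decalin); C2 and C3 arise as a mixture that is erased in steps 10 and 11. The step needs hydrogen-atom transfer to the 1,1-disubstituted alkene in preference to the monosubstituted side-chain vinyl group and intermolecular capture of the C10 radical ahead of 6-exo cyclisation onto that vinyl group, which the intrinsically faster transfer to 1,1-disubstituted alkenes and an excess of 21 should secure. Ring closure ahead of enolate protonation is favoured by the gem-dimethyl (Thorpe–Ingold) effect and by the high electrophilicity of the aldehyde.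

Step 10
Reactants: 22 the β-hydroxy ester
Product: 23 methyl (13S)-8,8-(ethylenedioxy)-3-oxo-13-(triethylsilyloxy)-17-norlabd-14-ene-2-carboxylate
Conditions: Dess–Martin periodinane, CH2Cl2, 0 → 20 °C
Reagents that add atoms: none
Why: Dess–Martin oxidation of the secondary alcohol should give the β-keto ester and thereby converge all C2/C3 diastereomers from step 9.

Step 11
Reactants: 23 the β-keto ester
Product: 24 (13S)-8,8-(ethylenedioxy)-13-(triethylsilyloxy)-17-norlabd-14-en-3-one
Conditions: LiCl, H2O, DMSO, 140 °C
Reagents that add atoms: none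
Why: Krapcho dealkoxycarbonylation removes the ester that served as activating group of the two-carbon acceptor, leaving C2 as CH2 and C3 as the ketone.

Step 12
Reactants: 24 the C3 ketone
Product: 25 (13S)-8,8-(ethylenedioxy)-13-(triethylsilyloxy)-17-norlabd-14-en-3α-ol
Conditions: LiBH(s-Bu)3, THF, −78 → 0 °C; then H2O
Reagents that add atoms: none
Why: The bulky trialkylborohydride should attack the 4,4-dimethyl-3-ketone from the equatorial direction (steric approach control), giving the axial 3α-alcohol required, as is general for hindered hydrides on 4,4-dimethyl-3-oxo terpenoids.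

Step 13
Reactants: 25 the 3α-alcohol
Product: 26 (13S)-3α,13-dihydroxy-17-norlabd-14-en-8-one
Conditions: 1 M aq HCl, THF, 0 → 20 °C
Reagents that add atoms: water, O
Why: Dilute aqueous acid should hydrolyse the dioxolane and the tertiary silyl ether in one operation (acetal hydrolysis and desilylation), and C9, now α to the C8 ketone, can only equilibrate to the more stable equatorial side-chain arrangement that is already present.

Step 14
Reactants: 26 the keto diol
Product: 27 (13S)-labda-8(17),14-diene-3α,13-diol
Conditions: Ph3PCH3Br, KOt-Bu (excess), THF, 0 → 65 °C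
Reagents that add atoms: methyltriphenylphosphonium bromide, C[P+](c1ccccc1)(c1ccccc1)c1ccccc1.[Br-]
Why: Wittig methylenation of the hindered C8 ketone with excess ylide (the two hydroxyls carried as alkoxides) installs the exocyclic C8=C17 alkene, any enolisation at C9 returning the thermodynamically preferred equatorial side chain.

Step 15
Reactants: 27 the diene diol
Product: 28 (13S)-labda-8(17),14-diene-3α,13-diyl diacetate (target)
Conditions: Ac2O, DMAP, Et3N, CH2Cl2, 40 °C
Reagents that add atoms: acetic anhydride, CC(=O)OC(C)=O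
Why: Acylation with acetic anhydride under nucleophilic catalysis by DMAP should esterify both the hindered axial secondary alcohol and the tertiary allylic alcohol without ionising the latter, giving the target.

**Compound list**

1 | (S)-(+)-linalool, (3S)-3,7-dimethylocta-1,6-dien-3-ol | C=C[C@](C)(CCC=C(C)C)O | starting material
2 | (S)-linalool triethylsilyl ether | C=C[C@](C)(CCC=C(C)C)O[Si](CC)(CC)CC | intermediate
3 | secondary ozonide (1,2,4-trioxolane) of 2 at the trisubstituted alkene | C=C[C@](C)(CCC1OOC(C)(C)O1)O[Si](CC)(CC)CC | intermediate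
4 | (S)-4-methyl-4-(triethylsilyloxy)hex-5-enal | C=C[C@](C)(CCC=O)O[Si](CC)(CC)CC | intermediate
5 | (S)-4-methyl-4-(triethylsilyloxy)hex-5-enoic acid | C=C[C@](C)(CCC(=O)O)O[Si](CC)(CC)CC | intermediate
6 | 2-thioxopyridin-1(2H)-yl ester of 5 (Barton ester) | C=C[C@](C)(CCC(=O)ON1C=CC=CC1=S)O[Si](CC)(CC)CC | intermediate
7 | (S)-5-iodo-3-methyl-3-(triethylsilyloxy)pent-1-ene | C=C[C@](C)(CCI)O[Si](CC)(CC)CC | intermediate
8 | 1,4-dioxaspiro[4.5]dec-6-en-8-one | O=C1C=CC2(OCCO2)CC1 | starting material
9 | Grignard reagent of 7 (alkylmagnesium iodide) | C=C[C@](C)(CC[Mg]I)O[Si](CC)(CC)CC | intermediate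
10 | iodomagnesium enolate of the conjugate adduct (C9 set) | C=C[C@](C)(CC[C@H]1C3(OCCO3)CCC(O[Mg]I)=C1)O[Si](CC)(CC)CC | intermediate
11 | Mannich base, 7-(dimethylaminomethyl) ketone | C=C[C@](C)(CC[C@H]1C3(OCCO3)CCC(=O)C1CN(C)C)O[Si](CC)(CC)CC | intermediate
12 | trimethylammonium iodide of 11 | C=C[C@](C)(CC[C@H]1C3(OCCO3)CCC(=O)C1C[N+](C)(C)C)O[Si](CC)(CC)CC.[I-] | intermediate
13 | (6R)-7-methylidene-6-[(3S)-3-methyl-3-(triethylsilyloxy)pent-4-en-1-yl]-1,4-dioxaspiro[4.5]decan-8-one | C=C[C@](C)(CC[C@H]1C3(OCCO3)CCC(=O)C1=C)O[Si](CC)(CC)CC | intermediate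
14 | isobutyronitrile | CC(C)C#N | starting material
15 | 2-lithio-2-methylpropanenitrile | [Li]C(C)(C)C#N | intermediate
16 | lithium alkoxide of the 1,2-adduct (O syn to the C9 side chain) | C=C[C@](C)(CC[C@H]1C3(OCCO3)CC[C@](C1=C)(O[Li])C(C)(C)C#N)O[Si](CC)(CC)CC | intermediate
17 | (6R,8R)-8-(2-cyanopropan-2-yl)-7-methylidene-6-[(3S)-3-methyl-3-(triethylsilyloxy)pent-4-en-1-yl]-1,4-dioxaspiro[4.5]decan-8-yl methyl carbonate | C=C[C@](C)(CC[C@H]1C3(OCCO3)CC[C@](C1=C)(OC(=O)OC)C(C)(C)C#N)O[Si](CC)(CC)CC | intermediate
18 | 2-methyl-2-[(6R,8R)-7-methylidene-6-[(3S)-3-methyl-3-(triethylsilyloxy)pent-4-en-1-yl]-1,4-dioxaspiro[4.5]decan-8-yl]propanenitrile (C5 and C9 substituents cis) | C=C[C@](C)(CC[C@H]1C3(OCCO3)CC[C@H](C1=C)C(C)(C)C#N)O[Si](CC)(CC)CC | intermediate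
19 | N-(diisobutylaluminio)aldimine of 18 | C=C[C@](C)(CC[C@H]1C3(OCCO3)CC[C@H](C1=C)C(C)(C)C=N[Al](CC(C)C)CC(C)C)O[Si](CC)(CC)CC | intermediate
20 | 2-methyl-2-[(6R,8R)-7-methylidene-6-[(3S)-3-methyl-3-(triethylsilyloxy)pent-4-en-1-yl]-1,4-dioxaspiro[4.5]decan-8-yl]propanal | C=C[C@](C)(CC[C@H]1C3(OCCO3)CC[C@H](C1=C)C(C)(C)C=O)O[Si](CC)(CC)CC | intermediate
21 | methyl acrylate | C=CC(=O)OC | starting material
22 | methyl (13S)-8,8-(ethylenedioxy)-3-hydroxy-13-(triethylsilyloxy)-17-norlabd-14-ene-2-carboxylate (5α-H, 9α-H, 10β-methyl; mixture at C2 and C3) | C=C[C@](C)(CC[C@H]1C3(OCCO3)CC[C@H]2C(C)(C)C(O)C(C(=O)OC)C[C@]12C)O[Si](CC)(CC)CC | intermediate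
23 | methyl (13S)-8,8-(ethylenedioxy)-3-oxo-13-(triethylsilyloxy)-17-norlabd-14-ene-2-carboxylate (C2 epimers and enol) | C=C[C@](C)(CC[C@H]1C3(OCCO3)CC[C@H]2C(C)(C)C(=O)C(C(=O)OC)C[C@]12C)O[Si](CC)(CC)CC | intermediate
24 | (13S)-8,8-(ethylenedioxy)-13-(triethylsilyloxy)-17-norlabd-14-en-3-one | C=C[C@](C)(CC[C@H]1C3(OCCO3)CC[C@H]2C(C)(C)C(=O)CC[C@]12C)O[Si](CC)(CC)CC | intermediate
25 | (13S)-8,8-(ethylenedioxy)-13-(triethylsilyloxy)-17-norlabd-14-en-3α-ol | C=C[C@](C)(CC[C@H]1C3(OCCO3)CC[C@H]2C(C)(C)[C@H](O)CC[C@]12C)O[Si](CC)(CC)CC | intermediate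
26 | (13S)-3α,13-dihydroxy-17-norlabd-14-en-8-one | C=C[C@](C)(CC[C@H]1C(=O)CC[C@H]2C(C)(C)[C@H](O)CC[C@]12C)O | intermediate
27 | (13S)-labda-8(17),14-diene-3α,13-diol | C=C[C@](C)(CC[C@H]1C(=C)CC[C@H]2C(C)(C)[C@H](O)CC[C@]12C)O | intermediate
28 | (13S)-labda-8(17),14-diene-3α,13-diyl diacetate | C=C[C@](C)(CC[C@H]1C(=C)CC[C@H]2C(C)(C)[C@H](OC(C)=O)CC[C@]12C)OC(C)=O | target

**Step count and risks**

Total step count: 15. Longest linear sequence: 15 steps (1 → 28; 8, 14 and 21 are commercial).

Steps most likely to fail:

Step 9. The iron enolate may be protonated by the alcoholic medium before it adds to the hindered aldehyde, and hydrogen-atom transfer to the side-chain vinyl group may compete. Fallback: from aldehyde 20 and acrylate 21 the reductive olefin–acceptor coupling is run so as to give the uncyclised conjugate adduct, the aldehyde ester F9. Ring A is then closed in a separate base-mediated intramolecular aldol addition (NaOMe, MeOH, 0 °C), so that ring closure rests on ordinary enolate chemistry; the route is rejoined at 22.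

Step 5. Capture of the magnesium enolate by the iminium salt may be incomplete, and enantioselectivity may erode on the γ,γ-dioxygenated enone. Fallback: from iodide 7 and enone 8, iodine–zinc exchange (Et2Zn, CuI cat.) gives the diorganozinc F1. Copper/phosphoramidite-catalysed conjugate addition (Cu(OTf)2, O,O'-(1,1'-binaphthyl-2,2'-diyl)-N,N-bis(1-phenylethyl)phosphoramidite, toluene, −30 °C) gives the zinc enolate F2, which is captured by formaldehyde in an aldol addition to give the hydroxymethyl ketone F3. Mesylation (MsCl, Et3N) to the mesylate F4 and elimination with DBU return the exocyclic enone 13.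

Step 7. Facial control in hydride delivery may be lost if the allylpalladium intermediate does not equilibrate, and β-hydride elimination to a diene may compete. Fallback: the alkoxide 16 is protonated instead of acylated, giving the tertiary allylic alcohol F5. Oxorhenium-catalysed 1,3-transposition (Ph3SiOReO3, Et2O) gives the primary allylic alcohol F6 with a tetrasubstituted ring alkene. Mitsunobu reaction with 2-nitrobenzenesulfonylhydrazide (PPh3, diethyl azodicarboxylate, THF, −30 → 20 °C) gives the sulfonylhydrazine F7, which loses sulfinic acid to the allylic diazene F8. Sigmatropic loss of dinitrogen delivers hydrogen to C5 on the face anti to the C9 side chain and regenerates the exocyclic alkene, rejoining the route at nitrile 18.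

**Further compounds**

F1 | step 5 | bis[(3S)-3-methyl-3-(triethylsilyloxy)pent-4-en-1-yl]zinc | [Zn](CC[C@@](C)(C=C)O[Si](CC)(CC)CC)CC[C@@](C)(C=C)O[Si](CC)(CC)CC
F2 | step 5 | alkylzinc enolate of the conjugate adduct | C=C[C@](C)(CC[C@H]1C3(OCCO3)CCC(O[Zn]CC[C@@](C)(C=C)O[Si](CC)(CC)CC)=C1)O[Si](CC)(CC)CC
F3 | step 5 | (6R)-7-(hydroxymethyl)-6-[(3S)-3-methyl-3-(triethylsilyloxy)pent-4-en-1-yl]-1,4-dioxaspiro[4.5]decan-8-one | C=C[C@](C)(CC[C@H]1C3(OCCO3)CCC(=O)C1CO)O[Si](CC)(CC)CC
F4 | step 5 | methanesulfonate of F3 | C=C[C@](C)(CC[C@H]1C3(OCCO3)CCC(=O)C1COS(C)(=O)=O)O[Si](CC)(CC)CC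
F5 | step 7 | tertiary allylic alcohol, 2-[(6R,8R)-8-hydroxy-7-methylidene-6-[(3S)-3-methyl-3-(triethylsilyloxy)pent-4-en-1-yl]-1,4-dioxaspiro[4.5]decan-8-yl]-2-methylpropanenitrile | C=C[C@](C)(CC[C@H]1C3(OCCO3)CC[C@](C1=C)(O)C(C)(C)C#N)O[Si](CC)(CC)CC
F6 | step 7 | primary allylic alcohol, 2-[(6R)-7-(hydroxymethyl)-6-[(3S)-3-methyl-3-(triethylsilyloxy)pent-4-en-1-yl]-1,4-dioxaspiro[4.5]dec-7-en-8-yl]-2-methylpropanenitrile | C=C[C@](C)(CC[C@H]1C3(OCCO3)CCC(C(C)(C)C#N)=C1CO)O[Si](CC)(CC)CC
F7 | step 7 | N-allylic N-(2-nitrobenzenesulfonyl)hydrazine from F6 | C=C[C@](C)(CC[C@H]1C3(OCCO3)CCC(C(C)(C)C#N)=C1CN(N)S(=O)(=O)c4ccccc4[N+](=O)[O-])O[Si](CC)(CC)CC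
F8 | step 7 | allylic monoalkyl diazene from F7 | C=C[C@](C)(CC[C@H]1C3(OCCO3)CCC(C(C)(C)C#N)=C1CN=N)O[Si](CC)(CC)CC
F9 | step 9 | open-chain conjugate adduct, methyl 3-[(6R,7S,8R)-7-methyl-6-[(3S)-3-methyl-3-(triethylsilyloxy)pent-4-en-1-yl]-8-(2-methyl-1-oxopropan-2-yl)-1,4-dioxaspiro[4.5]decan-7-yl]propanoate | C=C[C@](C)(CC[C@H]1C3(OCCO3)CC[C@@H](C(C)(C)C=O)[C@]1(C)CCC(=O)OC)O[Si](CC)(CC)CC
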